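**Strategy.** Ring A (the seven-membered carbocycle C1, C5–C10) is traced back to a cyclopentanone. The C5–C6–C7–C8–C9 segment, already fused to the cis γ-lactone (ring B: C6, C7, C11, C12, O), is a five-membered ketone. C1 (bearing C2) and C10 (bearing its methyl) come from the two sp carbons of methyl but-2-ynoate, spliced between C5 and C9. In one operation, enamine–ynoate [2+2] cycloaddition and opening of the cyclobutene form C9–C10 and C1–C5, enlarge the ring by two carbons and install the C2 ester and the C10 methyl. The precursor is the C5=C9 pyrrolidine enamine of the bicyclic keto lactone that already holds C6, C7 and C11.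

Key step: step 7

Numbering used: C1 tertiary carbinol carbon; C2 side-chain ketone; C3 side-chain CH2; C4 side-chain CH(OH); C5 angelate carbon; C6 lactone O–CH; C7 ring-fusion CH; C8, C9 ring CH2; C10 ring CH(CH3); C11 lactone CH(CH3); C12 lactone carbonyl.

Assumption: (S)-2-(cyclopent-2-en-1-yl)acetic acid is taken as purchasable in enantiopure form; if only the racemate is on offer it would first be resolved as a diastereomeric ammonium salt.

Step 1
Reactants: 1 (S)-2-(cyclopent-2-en-1-yl)acetic acid
Product: 3 cis-fused C5-hydroxy lactone (OH trans to the lactone oxygen), via trans-epoxy acid 2 (not isolated)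
Conditions: mCPBA, CH2Cl2, 0 °C to rt; then TsOH·H2O (cat.), rt
Reagents that add atoms: 3-chloroperoxybenzoic acid (mCPBA), O=C(OO)c1cccc(Cl)c1
Why: Prilezhaev epoxidation should occur mainly on the ring face away from the CH2CO2H arm, and acid-catalysed 5-exo opening of that trans-epoxide by the carboxyl group (inversion at C6) can only give the cis-fused γ-lactone with the C5 hydroxyl trans to the lactone oxygen, so C6 and C5 follow from C7; the cis-epoxide cannot lactonise and is removed.

Step 2
Reactants: 3 cis-fused C5-hydroxy lactone
Product: 4 C5 triethylsilyl ether of 3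
Conditions: TESCl, imidazole, DMF, 0 °C to rt
Reagents that add atoms: chlorotriethylsilane, CC[Si](Cl)(CC)CC
Why: Standard silylation of a secondary alcohol; the silyl ether masks the hydroxyl during the enolate steps and is removed in the oxidation step.

Step 3
Reactants: 4 C5 triethylsilyl ether of 3; 5 iodomethane
Product: 7 C11-epimeric methyl lactone (methyl cis to H7), via lithium enolate 6 (not isolated)
Conditions: LDA, THF, −78 °C; MeI, −78 to −40 °C
Reagents that add atoms: iodomethane, CI
Why: Alkylation of the lactone lithium enolate; iodomethane approaches the convex face of the cis-bicyclo[3.3.0] enolate and gives the C11 epimer with methyl cis to H7, a cleanly formed but wrong configuration that step 4 corrects.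

Step 4
Reactants: 7 C11-epimeric methyl lactone
Product: 9 methyl lactone of target C11 configuration (methyl on the concave face), via lithium enolate 8 (not isolated)
Conditions: LDA, THF, −78 °C; then 2,6-di-tert-butyl-4-methylphenol, THF, −78 °C
Reagents that add atoms: none
Why: Kinetic protonation of the re-formed enolate by a bulky phenol from the convex face should place H11 cis to H7 and push the methyl to the concave face, which is the C11 configuration of the target.

Step 5
Reactants: 9 methyl lactone of target C11 configuration
Product: 11 bicyclic keto lactone, via C5 alcohol 10 (not isolated)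
Conditions: Jones reagent (CrO3, H2SO4, H2O), acetone, 0 °C
Reagents that add atoms: none
Why: Jones oxidation: the aqueous acid cleaves the silyl ether and chromic acid oxidises the liberated secondary alcohol to the ketone under non-basic conditions that leave C11 and the lactone untouched; C6 cannot epimerise because only the cis ring fusion is possible.

Step 6
Reactants: 11 bicyclic keto lactone; 12 pyrrolidine
Product: 13 pyrrolidine enamine of 11 (C5=C9)
Conditions: pyrrolidine (1.5 equiv), TsOH (cat.), 4 Å MS, toluene, rt
Reagents that add atoms: pyrrolidine, C1CCNC1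
Why: Enamine condensation of a cyclopentanone; the double bond should form toward the C9 methylene because a C5=C6 enamine would sit at the ring-fusion carbon that carries the acyloxy group and suffer allylic strain, and room temperature with near-stoichiometric amine limits aminolysis of the lactone.

Step 7
Reactants: 13 pyrrolidine enamine of 11; 14 methyl but-2-ynoate
Product: 16 ring-expanded dienamine ester, via amino cyclobutene 15 (not isolated)
Conditions: methyl but-2-ynoate (2 equiv), MeCN, 80 °C, sealed tube
Reagents that add atoms: methyl but-2-ynoate, CC#CC(=O)OC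
Why: Stepwise [2+2] cycloaddition of an enamine with an acetylenic ester followed by ring opening (the classical two-carbon ring enlargement): nucleophilic C9 of 13 adds to the β-carbon (C10) of the ynoate and the allenolate carbon C1 closes onto the iminium carbon C5. This 4-exo-trig closure gives the bicyclo[3.2.0] amino cyclobutene 15 on the face opposite the lactone, and its C5 and C9 stereocentres are transient. The push–pull cyclobutene (donor nitrogen on C5, acceptor ester on C1) then breaks the C5–C9 bond by 4π-electrocyclic or zwitterionic opening, so the seven-membered ring arises by ring expansion and contains the cis,cis-dienamine. No stereocentre is created in 16, and C6, C7 and C11 are not involved. The step needs enamine regiochemistry toward C9 (secured in step 6 by the substituted, oxygenated C6) and head-to-tail addition (secured by the ester polarising the alkyne); the alkyne methyl only slows the addition, hence heating with excess ynoate.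

Step 8
Reactants: 16 ring-expanded dienamine ester
Product: 17 β-keto ester (drawn as its hydrogen-bonded dienol)
Conditions: 1 M HCl, THF, rt
Reagents that add atoms: water, O
Why: Acid hydrolysis of the vinylogous carbamate (C-protonation, iminium hydrolysis) releases pyrrolidine and gives the β-keto ester, expected largely as the chelated dienol in equilibrium with its keto tautomers; dilute acid at room temperature leaves the lactone, the methyl ester and C11 alone, and no stereocentre is formed.

Step 9
Reactants: 17 β-keto ester
Product: 18 9,10-dihydro β-keto ester (enol form drawn)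
Conditions: H2 (1 atm), Pd/C, EtOAc, rt
Reagents that add atoms: none
Why: Heterogeneous catalytic hydrogenation adds H2 syn to the trisubstituted C9=C10 bond (the chelated tetrasubstituted enol is inert) from the face away from the lactone ring attached below C6 and C7, which should put H10 cis to H6 and H7 and the C10 methyl on the lactone face as in the target; this selectivity rests on sterics alone.

Step 10
Reactants: 18 9,10-dihydro β-keto ester
Product: 19 β-hydroxy ester (C1 epimers)
Conditions: NaBH4, MeOH, −20 °C
Reagents that add atoms: none
Why: Borohydride reduction of the ketone tautomer gives the β-hydroxy ester; hydride should enter anti to the C6 oxygen, but the configurations at C5 and C1 do not matter because both carbons become sp2 in step 11, and NaBH4 in cold methanol leaves the lactone and the ester intact.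

Step 11
Reactants: 19 β-hydroxy ester
Product: 21 conjugated enoate (C1=C5), via mesylate 20 (not isolated)
Conditions: MsCl, Et3N, CH2Cl2, 0 °C; then DBU, rt
Reagents that add atoms: none
Why: Mesylation and base-induced E1cB elimination through the ester enolate gives the C1=C5 enoate from either C1 epimer; only C1 carries an acidic hydrogen, so the double bond cannot form toward C6, and brief exposure to DBU at room temperature should not enolise the lactone.

Step 12
Reactants: 21 conjugated enoate
Product: 23 enoic acid lactone, via hydroxy diacid 22 (not isolated)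
Conditions: LiOH, THF–H2O, rt to 40 °C; then 1 M HCl (pH 2), rt
Reagents that add atoms: lithium hydroxide, [Li+].[OH-]
Why: Saponification cleaves the conjugated methyl ester; the lactone opens as well but closes again on acidification because only the C12 carboxyl can reach the C6 hydroxyl (C2 is trans to C6 across C1=C5), and C11 is safe since hydroxide adds to the lactone carbonyl faster than it enolises it and a carboxylate does not enolise.

Step 13
Reactants: 23 enoic acid lactone
Product: 25 allylic alcohol (C2 CH2OH), via mixed carbonic anhydride 24 (not isolated)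
Conditions: i-BuOCOCl, N-methylmorpholine, THF, −15 °C; then NaBH4, H2O, 0 °C
Reagents that add atoms: none
Why: Only the free carboxylic acid is activated by the chloroformate, and NaBH4 reduces the mixed carbonic anhydride to the primary allylic alcohol (1,2-reduction) while the lactone is inert at 0 °C; this is what tells C2 apart from C12.

Step 14
Reactants: 25 allylic alcohol
Product: 26 C2 tert-butyldiphenylsilyl ether of 25
Conditions: TBDPSCl, imidazole, DMF, rt
Reagents that add atoms: tert-butyl(chloro)diphenylsilane, CC(C)(C)[Si](Cl)(c1ccccc1)c1ccccc1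
Why: Silylation of the primary alcohol with a bulky, acid-stable silyl group that survives the epoxide hydrolysis and keeps the primary hydroxyl out of the later esterification.

Step 15
Reactants: 26 C2 tert-butyldiphenylsilyl ether of 25
Product: 27 C1–C5 epoxide on the face of H6 and H7
Conditions: mCPBA, NaHCO3, CH2Cl2, 0 °C
Reagents that add atoms: 3-chloroperoxybenzoic acid (mCPBA), O=C(OO)c1cccc(Cl)c1
Why: Prilezhaev epoxidation of the trisubstituted alkene; both allylic substituents (the C6 oxygen and the C10 methyl) and the lactone ring lie on one face, so the peracid should deliver oxygen to the opposite face, which fixes the C5–O bond in the target configuration and sets C1 up for inversion.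

Step 16
Reactants: 27 C1–C5 epoxide
Product: 28 trans-diol (C1 hydroxyl on the lactone face; C5 hydroxyl on the opposite face)
Conditions: HClO4 (cat.), THF–H2O (3:1), 0 °C to rt
Reagents that add atoms: water, O
Why: Acid-catalysed epoxide hydrolysis with anti opening at the tertiary carbon C1 (C5 is secondary and deactivated by the neighbouring acyloxy carbon): water enters on the lactone face with inversion at C1 while the epoxide oxygen stays on C5, giving the trans-diol with both carbinol centres as in the target.

Step 17
Reactants: 28 trans-diol; 29 angelic acid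
Product: 31 C5 angelate silyl ether, via mixed angelic anhydride 30 (not isolated)
Conditions: angelic acid, 2,4,6-Cl3C6H2COCl, Et3N, toluene, rt; then 28, 80 °C
Reagents that add atoms: angelic acid, C/C=C(/C)C(=O)O
Why: Yamaguchi-type esterification through the mixed anhydride acylates the secondary C5 hydroxyl with retention (the C–O bond is untouched); the tertiary C1 hydroxyl is too hindered to react, and leaving out a nucleophilic catalyst should preserve the Z geometry of the angelate.

Step 18
Reactants: 31 C5 angelate silyl ether
Product: 32 C5 angelate 1,2-diol (C1 and C2 hydroxyls)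
Conditions: HF·pyridine, pyridine, THF, 0 °C to rt
Reagents that add atoms: none
Why: Fluoride-mediated desilylation under buffered acidic conditions frees the primary alcohol without base, so neither angelate migration nor lactone epimerisation is expected.

Step 19
Reactants: 32 C5 angelate 1,2-diol
Product: 33 α-hydroxy aldehyde (C2 CHO)
Conditions: SO3·pyridine, DMSO, i-Pr2NEt, CH2Cl2, 0 °C
Reagents that add atoms: none
Why: Parikh–Doering oxidation converts the primary alcohol into the aldehyde at 0 °C without cleaving the 1,2-diol; the tertiary hydroxyl cannot be oxidised and the aldehyde has no α-hydrogen to epimerise or eliminate.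

Step 20
Reactants: 33 α-hydroxy aldehyde
Product: 34 C2 methyl carbinol (C2 epimers)
Conditions: MeTi(Oi-Pr)3, THF, −40 to 0 °C; aq. NH4Cl
Reagents that add atoms: methyltitanium triisopropoxide, C[Ti](OC(C)C)(OC(C)C)OC(C)C
Why: Chemoselective carbonyl addition: the methyltitanium reagent adds to aldehydes but not to esters, lactones or enoates, so only C2 is methylated; the new C2 stereocentre is not controlled and is destroyed in step 21.

Step 21
Reactants: 34 C2 methyl carbinol
Product: 35 methyl ketone (C1 acetyl)
Conditions: Dess–Martin periodinane, NaHCO3, CH2Cl2, rt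
Reagents that add atoms: none
Why: Dess–Martin oxidation of the secondary carbinol gives the α-hydroxy methyl ketone; the tertiary hydroxyl is inert and the buffered neutral conditions spare the angelate and C11.

Step 22
Reactants: 35 methyl ketone; 36 acetaldehyde
Product: 38 target CNP0321985.1, via boron enolate 37 (not isolated)
Conditions: (+)-Ipc2BCl (2.2 equiv), Et3N, Et2O, 0 °C; MeCHO, −78 to −20 °C; H2O2, pH 7 buffer, MeOH, 0 °C
Reagents that add atoms: acetaldehyde, CC=O
Why: Boron-mediated aldol addition of a diisopinocampheylboron enolate: enolisation can only occur toward the methyl group (C1 is quaternary, so the β-angeloyloxy group cannot be eliminated), and the isopinocampheyl ligands of the (+)-reagent (from (−)-α-pinene) should direct the enolate to the si face of acetaldehyde to give the (4R)-carbinol; oxidative work-up releases the target.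

**Compound list**

1 | (S)-2-(cyclopent-2-en-1-yl)acetic acid | OC(=O)C[C@H]1C=CCC1 | starting material
2 | 2-(2,3-epoxycyclopentyl)acetic acid, epoxide trans to the side chain | OC(=O)C[C@@H]1CC[C@H]2O[C@@H]12 | intermediate
3 | cis-fused hydroxy lactone, C5 hydroxyl trans to the lactone oxygen | O=C1O[C@H]2[C@H](O)CC[C@H]2C1 | intermediate
4 | C5 triethylsilyl ether of 3 | O=C1O[C@H]2[C@H](O[Si](CC)(CC)CC)CC[C@H]2C1 | intermediate
5 | iodomethane | CI | starting material
6 | lithium enolate of 4 (C11=C12) | [Li]OC=1O[C@H]2[C@H](O[Si](CC)(CC)CC)CC[C@H]2C=1 | intermediate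
7 | C11-epimeric methyl lactone, methyl on the convex face (cis to H7), C5 OTES | O=C1O[C@H]2[C@H](O[Si](CC)(CC)CC)CC[C@H]2[C@@H]1C | intermediate
8 | lithium enolate of 7 | [Li]OC=1O[C@H]2[C@H](O[Si](CC)(CC)CC)CC[C@H]2C=1C | intermediate
9 | methyl lactone of target C11 configuration, methyl on the concave face (H11 cis to H7), C5 OTES | O=C1O[C@H]2[C@H](O[Si](CC)(CC)CC)CC[C@H]2[C@H]1C | intermediate
10 | C5 alcohol of 9 | O=C1O[C@H]2[C@H](O)CC[C@H]2[C@H]1C | intermediate
11 | bicyclic keto lactone (C5 ketone, cis-fused lactone, C11 methyl) | O=C1O[C@H]2C(=O)CC[C@H]2[C@H]1C | intermediate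
12 | pyrrolidine | C1CCNC1 | starting material
13 | pyrrolidine enamine of 11 (C5=C9) | O=C1O[C@H]2C(N3CCCC3)=CC[C@H]2[C@H]1C | intermediate
14 | methyl but-2-ynoate | CC#CC(=O)OC | starting material
15 | lactone-fused amino cyclobutene (bicyclo[3.2.0]heptene: C5 pyrrolidinyl, C1 CO2Me, C10 methyl; new bonds on the face opposite the lactone) | O=C1O[C@H]2[C@]3(N4CCCC4)C(C(=O)OC)=C(C)[C@@H]3C[C@H]2[C@H]1C | intermediate
16 | ring-expanded dienamine ester (C5 pyrrolidinyl, C5=C1 with CO2Me, C10(Me)=C9) | O=C1O[C@H]2C(N3CCCC3)=C(C(=O)OC)C(C)=CC[C@H]2[C@H]1C | intermediate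
17 | ring-expanded β-keto ester, drawn as the chelated dienol | O=C1O[C@H]2C(O)=C(C(=O)OC)C(C)=CC[C@H]2[C@H]1C | intermediate
18 | 9,10-dihydro β-keto ester, enol form drawn, C10 methyl on the lactone face | O=C1O[C@H]2C(O)=C(C(=O)OC)[C@@H](C)CC[C@H]2[C@H]1C | intermediate
19 | β-hydroxy ester, C5 hydroxyl cis to the lactone oxygen, C1 epimers | O=C1O[C@H]2[C@@H](O)C(C(=O)OC)[C@@H](C)CC[C@H]2[C@H]1C | intermediate
20 | C5 mesylate of 19 | O=C1O[C@H]2[C@@H](OS(C)(=O)=O)C(C(=O)OC)[C@@H](C)CC[C@H]2[C@H]1C | intermediate
21 | conjugated enoate (C2 methyl ester, C1=C5) | O=C1O[C@H]2C=C(C(=O)OC)[C@@H](C)CC[C@H]2[C@H]1C | intermediate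
22 | ring-opened hydroxy diacid (dilithium salt in the flask, drawn as the acid) | O=C(O)[C@H](C)[C@@H]1CC[C@H](C)C(C(=O)O)=C[C@@H]1O | intermediate
23 | enoic acid lactone (C2 CO2H) | O=C1O[C@H]2C=C(C(=O)O)[C@@H](C)CC[C@H]2[C@H]1C | intermediate
24 | mixed isobutyl carbonic anhydride of 23 | O=C1O[C@H]2C=C(C(=O)OC(=O)OCC(C)C)[C@@H](C)CC[C@H]2[C@H]1C | intermediate
25 | allylic alcohol (C2 CH2OH) | O=C1O[C@H]2C=C(CO)[C@@H](C)CC[C@H]2[C@H]1C | intermediate
26 | C2 tert-butyldiphenylsilyl ether of 25 | O=C1O[C@H]2C=C(CO[Si](c3ccccc3)(c3ccccc3)C(C)(C)C)[C@@H](C)CC[C@H]2[C@H]1C | intermediate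
27 | C1–C5 epoxide on the face of H6 and H7 (trans to lactone oxygen and C10 methyl) | O=C1O[C@H]2[C@@H]3O[C@]3(CO[Si](c4ccccc4)(c4ccccc4)C(C)(C)C)[C@@H](C)CC[C@H]2[C@H]1C | intermediate
28 | trans-diol: C1 hydroxyl on the lactone face, C5 hydroxyl on the opposite face, C2 OTBDPS | O[C@H]1[C@@H]2OC(=O)[C@H](C)[C@@H]2CC[C@H](C)[C@@]1(O)CO[Si](c1ccccc1)(c1ccccc1)C(C)(C)C | intermediate
29 | angelic acid, (Z)-2-methylbut-2-enoic acid | C/C=C(/C)C(=O)O | starting material
30 | angelic 2,4,6-trichlorobenzoic anhydride | C/C=C(/C)C(=O)OC(=O)c1c(Cl)cc(Cl)cc1Cl | intermediate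
31 | C5 angelate of 28 | C/C=C(/C)C(=O)O[C@H]1[C@@H]2OC(=O)[C@H](C)[C@@H]2CC[C@H](C)[C@@]1(O)CO[Si](c1ccccc1)(c1ccccc1)C(C)(C)C | intermediate
32 | C5 angelate 1,2-diol (C1 hydroxyl, C2 CH2OH) | C/C=C(/C)C(=O)O[C@H]1[C@@H]2OC(=O)[C@H](C)[C@@H]2CC[C@H](C)[C@@]1(O)CO | intermediate
33 | α-hydroxy aldehyde (C2 CHO) | C/C=C(/C)C(=O)O[C@H]1[C@@H]2OC(=O)[C@H](C)[C@@H]2CC[C@H](C)[C@@]1(O)C=O | intermediate
34 | C2 methyl carbinol (1-hydroxyethyl on C1, C2 epimers) | C/C=C(/C)C(=O)O[C@H]1[C@@H]2OC(=O)[C@H](C)[C@@H]2CC[C@H](C)[C@@]1(O)C(C)O | intermediate
35 | methyl ketone (C1 acetyl) | C/C=C(/C)C(=O)O[C@H]1[C@@H]2OC(=O)[C@H](C)[C@@H]2CC[C@H](C)[C@@]1(O)C(C)=O | intermediate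
36 | acetaldehyde | CC=O | starting material
37 | diisopinocampheylboron enolate of 35 | C/C=C(/C)C(=O)O[C@H]1[C@@H]2OC(=O)[C@H](C)[C@@H]2CC[C@H](C)[C@@]1(O)C(=C)OB([C@H]1C[C@H]2C[C@@H]([C@@H]1C)C2(C)C)[C@H]1C[C@H]2C[C@@H]([C@@H]1C)C2(C)C | intermediate
38 | CNP0321985.1 | C/C=C(/C)C(=O)O[C@H]1[C@@H]2OC(=O)[C@H](C)[C@@H]2CC[C@H](C)[C@@]1(O)C(=O)C[C@@H](C)O | target

**Total step count:** 22.
**Longest linear sequence:** 22 steps from 1 (compounds 5, 12, 14, 29 and 36 are bought).

**Steps most likely to fail**

1. Step 7. The methyl-substituted ynoate is a sluggish electrophile. At the temperature needed, the enamine may be lost to other paths before the four-membered ring closes: aminolysis of the lactone by liberated amine, or a Michael addition that stops at the open-chain adduct. Fallback, a Lewis-acid-promoted [2+2] cycloaddition of a silyl enol ether with the same alkynoate: keto lactone 11 is treated with TBSOTf and Et3N to give the silyl enol ether F1, again toward C9. F1 and methyl but-2-ynoate 14 with EtAlCl2 in CH2Cl2 at −78 °C give the siloxy cyclobutene F2. HF·pyridine removes the silyl group and the cyclobutenol fragments by retro-aldol cleavage of C5–C9 to the β-keto ester 17, where the route is rejoined.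

2. Step 16. Ionisation at the tertiary C1 may run ahead of capture by water, so that a hydride shift from C2 or loss of facial fidelity competes with anti addition. Fallback, reagent-controlled epoxidation on the other face followed by substitution at C5: allylic alcohol 25 is epoxidised under Sharpless conditions with D-(−)-diethyl tartrate (Ti(Oi-Pr)4, t-BuOOH, 4 Å MS, CH2Cl2, −20 °C) to the epoxy alcohol F3, which carries the oxirane on the lactone face. Opening of F3 at C5 with angelic acid 29 mediated by Ti(Oi-Pr)4 (inversion at C5, C1–O retained) gives the angelate diol 32 directly.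

3. Step 22. Facial discrimination of the small aldehyde by the chiral boron enolate may be poor, so that the C4 epimer forms alongside the product. Fallback, reduction instead of carbon–carbon bond formation to set C4: methyl ketone 35 is C-acetylated by soft enolisation (MgBr2·OEt2, i-Pr2NEt, 1-acetylbenzotriazole, CH2Cl2) to the 1,3-diketone F4. Noyori asymmetric hydrogenation of F4 (RuCl2[(R)-BINAP], H2, MeOH) should reduce only the unhindered C4 carbonyl, with the (R) sense known for β-dicarbonyl substrates, and give target 38; the C2 ketone next to the quaternary C1 should stay.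

**Further compounds**

F1 | step 7 | tert-butyldimethylsilyl enol ether of 11 (C5=C9) | O=C1O[C@H]2C(O[Si](C)(C)C(C)(C)C)=CC[C@H]2[C@H]1C
F2 | step 7 | lactone-fused siloxy cyclobutene (C5 OTBS, C1 CO2Me, C10 methyl) | O=C1O[C@H]2[C@]3(O[Si](C)(C)C(C)(C)C)C(C(=O)OC)=C(C)[C@@H]3C[C@H]2[C@H]1C
F3 | step 16 | epoxy alcohol with the C1–C5 oxirane on the lactone face (C2 CH2OH) | O=C1O[C@H]2[C@H]3O[C@@]3(CO)[C@@H](C)CC[C@H]2[C@H]1C
F4 | step 22 | 1,3-diketone (C2 and C4 carbonyls) | C/C=C(/C)C(=O)O[C@H]1[C@@H]2OC(=O)[C@H](C)[C@@H]2CC[C@H](C)[C@@]1(O)C(=O)CC(C)=O
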